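What was left over at the last reading of each old run was the part of the charge not standing as target: 58.9% at 0.70 mM on Wednesday, 75.5% at 3.4 mM on Saturday.

| setting | Wednesday's | Saturday's | south-west | south | west | north |
|---|---|---|---|---|---|---|
| solid substrate | 0.70 mM | 3.4 mM | 2.0 mM | 0.50 mM | 1.0 mM | 3.0 mM |
| remark | run made earlier | run made earlier |  |  |  |  |
| time |  |  | 5.0 min | 5.0 min | 5.0 min | 5.0 min |

| run | time / min | target / % |
|---|---|---|
| Wednesday's | 0.667 | 14.2 |
| Wednesday's | 1.33 | 26.5 |
| Wednesday's | 2.00 | 31.4 |
| Wednesday's | 2.50 | 34.6 |
| Wednesday's | 3.00 | 38.8 |
| Wednesday's | 4.00 | 41.1 |
| Saturday's | 0.667 | 3.8 |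
| Saturday's | 1.33 | 11.5 |
| Saturday's | 2.00 | 17.1 |
| Saturday's | 2.50 | 21.1 |
| Saturday's | 3.00 | 22.4 |
| Saturday's | 4.00 | 24.5 |

(each reading ± 1 percentage point)

- at the start none of the solid substrate is in solution
- what has only dissolved of solid substrate counts as not reacted
- a reading or a percentage of target counts all its forms, free or not

1. all flasks from highest to lowest amount of target, in percent of the solid substrate charged, at 5.0 min (south-west / south / west / north)
2. the amount of target, in percent of the solid substrate charged of the flask you put first, at 5.0 min
3. the amount of target, in percent of the solid substrate charged of the flask you put last, at 5.0 min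

I solved the yield, as a fraction of the charge, at both ends. For a thin charge I assumed a ceiling yield, for a heavy one a fixed amount of target, and I joined them as the ceiling divided by one plus N. Here N is the charge over the half-yield charge, the charge at which the yield is half its ceiling. The two last readings, each with a scatter of 1 percentage point, gave that charge as 3.28 mM and the ceiling as 49.9%. So N ran from 0.152 in south to 0.913 in north, and the yield from 43.3% to 26.1%, in the order of the charges. As a test I repeated this on the readings at 2.00 min, which gave 2.53 mM, less than before. One number therefore seemed to belong to one time of reading, and since mine came from 4.00 min, earlier than the asked 5.0 min, I expected my yields to lie low.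

The forecast gave south > west > south-west > north, with 47% (41% to 55%) first and 28% (24% to 32%) last, on the view that “percent yield falls as charge rises”. Its first value lay above mine.

The flask gave south > west > south-west > north, with 51.0% in south and 27.7% in north. At 5.0 min, self-condensation product held 69.2% of the charge in north against 41.3% in south. For south-west, 3.28 mM gives 31.0%, and the flask gave 31.2%.

    crystals ⇌ target, rate k1*(cs1 - [target]) while solid is left; crystals form when [target] > cs1 (solubility = 0.0220 mM, k = 1.70 /s)
    solid substrate ⇌ starting material, rate k2*(cs2 - [starting material]) while solid is left; crystals form when [starting material] > cs2 (solubility = 1.80 mM, k = 0.0320 /s)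
    2 starting material → self-condensation product (k = 10.0 /M/s)
    starting material + target → 2 target (k = 36.0 /M/s)
    starting material → target (k = 0.00490 /s)

A neighbour of north charged with 7.5 mM has N of 2.29, so the rule gives 15.2%. The computed flask gave 21.5%, more than the rule.

The runs are simulated for substances that don't exist.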